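**Plan**

1. Retrosynthetic cuts, in order: O7–Si; C3–C4 of ring C (the key cut, leaving an aroyl chloride on ring A and a racemic benzylic chloride next to ring B); the two C–Cl bonds (back to a hydroxy acid); the ether bond O1–C2; the carboxyl carbon and the prenyl group on ring A; the aryl–CO bond of a bromomethyl ketone.
2. Forward: 2,2-dimethylchroman (rings B and D ready-made) is bromoacetylated; resorcinol is turned into a 3-prenyl salicylate by two ortho-lithiations; the halves are joined through O1–C2; ring C is closed last and is the only ring made.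
3. Stereochemistry: C3 is the only stereocentre. It is set in the ring closure by a chiral bis(oxazoline)–nickel catalyst from a racemic chloride, and kept by a buffered desilylation.
4. Enabling feature: C4 (acyl carbon on ring A) and C3 (benzylic to ring B) are both natural electrophiles, and C3 flattens to a benzylic radical on halogen abstraction, so both enantiomers of the chloride converge.

Key step: step 11

Assumption: 2,2-dimethylchroman is taken as purchasable.
Assumption: the bis(oxazoline) is defined as the antipode leading to (R)-21; both antipodes of the ligand are equally available.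
Numbering: O1, C2, C3, C4 and ring A (C4a–C8a) as in chroman-4-one; ring C is the pyranone; ring B is the benzene ring of the 2,2-dimethylchroman-6-yl group and ring D its pyran ring.

**Route**

Step 1
Reactants: 1 2,2-dimethylchroman; 2 bromoacetyl bromide
Product: 3 2-bromo-1-(2,2-dimethylchroman-6-yl)ethan-1-one
Conditions: AlCl3 (1.1 equiv), CH2Cl2, –20 → 0 °C
Reagents that add atoms: bromoacetyl bromide (2), BrCC(Br)=O
Why: Friedel–Crafts acylation of the aryl ether should go para to the ring oxygen (C6), the ortho site C8 being more hindered.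

Step 2
Reactants: 4 resorcinol; 5 chloromethyl methyl ether
Product: 6 1,3-bis(methoxymethoxy)benzene
Conditions: NaH (2.2 equiv), DMF, 0 °C → rt
Reagents that add atoms: chloromethyl methyl ether (5), COCCl
Why: Williamson-type O-alkylation of both phenoxides installs the acetal groups that later direct the two lithiations.

Step 3
Reactants: 6 1,3-bis(methoxymethoxy)benzene; 7 prenyl bromide (1-bromo-3-methylbut-2-ene)
Product: 9 1,3-bis(methoxymethoxy)-2-(3-methylbut-2-en-1-yl)benzene, via 2-lithio-1,3-bis(methoxymethoxy)benzene 8 (not isolated)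
Conditions: n-BuLi, THF, 0 °C → rt; then CuI (10 mol %), 7, –78 °C → rt
Reagents that add atoms: prenyl bromide (7), CC(C)=CCBr
Why: directed ortho-metalation takes place at C2 between the two acetal oxygens, and copper-assisted alkylation of the aryllithium with the allylic bromide should give the linear (SN2) prenyl product.

Step 4
Reactants: 9 1,3-bis(methoxymethoxy)-2-(3-methylbut-2-en-1-yl)benzene; 10 allyl chloroformate
Product: 12 allyl 2,4-bis(methoxymethoxy)-3-(3-methylbut-2-en-1-yl)benzoate, via 4-lithio-1,3-bis(methoxymethoxy)-2-(3-methylbut-2-en-1-yl)benzene 11 (not isolated)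
Conditions: n-BuLi, TMEDA, THF, –20 → 0 °C; then cannulated into 10 (2 equiv), THF, –78 °C
Reagents that add atoms: allyl chloroformate (10), C=CCOC(Cl)=O
Why: a second directed ortho-metalation at the only kind of ring position left next to an acetal oxygen, followed by acylation of the aryllithium with a chloroformate under inverse addition, should give the ester directly.

Step 5
Reactants: 12 allyl 2,4-bis(methoxymethoxy)-3-(3-methylbut-2-en-1-yl)benzoate
Product: 13 allyl 2,4-dihydroxy-3-(3-methylbut-2-en-1-yl)benzoate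
Conditions: 3 M aq. HCl, THF/i-PrOH, 40 °C
Reagents that add atoms: none
Why: acid-catalysed acetal hydrolysis frees both phenols, while the hindered aryl ester resists hydrolysis and short, mild heating should spare the prenyl group from cyclising onto a neighbouring phenol.

Step 6
Reactants: 13 allyl 2,4-dihydroxy-3-(3-methylbut-2-en-1-yl)benzoate; 14 chlorotriisopropylsilane
Product: 15 allyl 2-hydroxy-3-(3-methylbut-2-en-1-yl)-4-(triisopropylsilyloxy)benzoate
Conditions: TIPSCl (1.1 equiv), imidazole, DMF, 0 °C → rt
Reagents that add atoms: chlorotriisopropylsilane (14), CC(C)[Si](Cl)(C(C)C)C(C)C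
Why: silylation should select the 4-OH, because the 2-OH is hydrogen-bonded to the ester carbonyl and flanked on both sides.

Step 7
Reactants: 15 allyl 2-hydroxy-3-(3-methylbut-2-en-1-yl)-4-(triisopropylsilyloxy)benzoate; 3 2-bromo-1-(2,2-dimethylchroman-6-yl)ethan-1-one
Product: 16 allyl 2-[2-(2,2-dimethylchroman-6-yl)-2-oxoethoxy]-3-(3-methylbut-2-en-1-yl)-4-(triisopropylsilyloxy)benzoate
Conditions: K2CO3, acetone, 40 °C
Reagents that add atoms: 2-bromo-1-(2,2-dimethylchroman-6-yl)ethan-1-one (3), CC1(C)CCc2cc(C(=O)CBr)ccc2O1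
Why: Williamson ether synthesis in which the highly reactive alpha-bromo ketone compensates for the hindered salicylate phenoxide, under carbonate conditions mild enough to keep the silyl ether and to avoid Dieckmann-type closure onto the ester.

Step 8
Reactants: 16 allyl 2-[2-(2,2-dimethylchroman-6-yl)-2-oxoethoxy]-3-(3-methylbut-2-en-1-yl)-4-(triisopropylsilyloxy)benzoate
Product: 17 rac-allyl 2-[2-(2,2-dimethylchroman-6-yl)-2-hydroxyethoxy]-3-(3-methylbut-2-en-1-yl)-4-(triisopropylsilyloxy)benzoate
Conditions: NaBH4, THF/MeOH, 0 °C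
Reagents that add atoms: none
Why: borohydride reduction takes the ketone and leaves the aryl ester, and the racemic carbinol centre needs no control because it is flattened in step 11.

Step 9
Reactants: 17 rac-allyl 2-[2-(2,2-dimethylchroman-6-yl)-2-hydroxyethoxy]-3-(3-methylbut-2-en-1-yl)-4-(triisopropylsilyloxy)benzoate
Product: 18 rac-2-[2-(2,2-dimethylchroman-6-yl)-2-hydroxyethoxy]-3-(3-methylbut-2-en-1-yl)-4-(triisopropylsilyloxy)benzoic acid
Conditions: Pd(PPh3)4 (3 mol %), morpholine, THF, rt; dilute citric acid work-up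
Reagents that add atoms: none
Why: Tsuji–Trost deallylation, in which zerovalent palladium ionises the allyl ester and morpholine takes up the allyl group, is neutral enough to leave the silyl ether, the prenyl group and the benzylic alcohol alone.

Step 10
Reactants: 18 rac-2-[2-(2,2-dimethylchroman-6-yl)-2-hydroxyethoxy]-3-(3-methylbut-2-en-1-yl)-4-(triisopropylsilyloxy)benzoic acid; 19 1-chloro-N,N,2-trimethylprop-1-en-1-amine
Product: 20 rac-2-[2-chloro-2-(2,2-dimethylchroman-6-yl)ethoxy]-3-(3-methylbut-2-en-1-yl)-4-(triisopropylsilyloxy)benzoyl chloride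
Conditions: 18 added to 19 (2.5 equiv), CH2Cl2, 0 °C → rt; volatiles removed in vacuo; used crude at once
Reagents that add atoms: 1-chloro-N,N,2-trimethylprop-1-en-1-amine (19), CC(C)=C(Cl)N(C)C
Why: the alpha-chloroenamine (Ghosez reagent) converts carboxylic acids to acid chlorides and alcohols to alkyl chlorides under neutral conditions with only an amide as by-product, so no HCl reaches the prenyl alkene, and adding 18 to excess reagent should chlorinate the alcohol before it can lactonise onto the acid chloride.

Step 11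
Reactants: 20 rac-2-[2-chloro-2-(2,2-dimethylchroman-6-yl)ethoxy]-3-(3-methylbut-2-en-1-yl)-4-(triisopropylsilyloxy)benzoyl chloride
Product: 21 (3R)-3-(2,2-dimethylchroman-6-yl)-8-(3-methylbut-2-en-1-yl)-7-(triisopropylsilyloxy)chroman-4-one
Conditions: NiCl2(dme) (10 mol %), 2,2'-(propane-2,2-diyl)bis(cis-4,5-diphenyl-4,5-dihydrooxazole) (22 mol %, the appropriate enantiomer), Mn powder (3 equiv), 2,6-dimethylbenzoic acid (0.75 equiv), 3 Å MS, DMA/THF 3:7, 20 °C; 20 added over several hours to 0.01 M
Reagents that add atoms: none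
Why: Proposed new method: zerovalent nickel, formed from NiCl2 and manganese, should insert into the aroyl C–Cl bond at C4, and after one-electron reduction the acylnickel abstracts chlorine from C3, so that both enantiomers of 20 give the same planar benzylic radical, which is caught by the ligand-bound nickel and released with C3–C4 formed by reductive elimination. The closest known reaction type is the nickel/bis(oxazoline)-catalysed enantioconvergent reductive coupling of acid chlorides with racemic secondary benzylic chlorides, known between two molecules but not as a ring closure nor with an aryloxy group beta to the benzylic carbon. Ring C closes by reductive elimination from a seven-membered acyl(benzyl)nickel chelate, formally a 6-exo-trig attack of C3 on the acyl carbon that leaves the carbonyl oxygen outside the ring. C3, the only stereocentre, is set under catalyst control by the C2-symmetric bis(oxazoline) at radical capture and reductive elimination, the substrate being racemic and free of any other stereocentre. The step needs ring closure to outrun beta-elimination of the ring A aryloxide, benzylic homocoupling and decarbonylation, which the ortho arrangement of the two electrophiles and slow addition at high dilution are meant to secure, while the C3 radical could reach the prenyl alkene only through a seven-membered transition state. Since no base is present and the temperature stays at 20 °C, the new C3–H next to the ketone should keep its configuration.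

Step 12
Reactants: 21 (3R)-3-(2,2-dimethylchroman-6-yl)-8-(3-methylbut-2-en-1-yl)-7-(triisopropylsilyloxy)chroman-4-one
Product: 22 (3R)-3-(2,2-dimethylchroman-6-yl)-7-hydroxy-8-(3-methylbut-2-en-1-yl)chroman-4-one (CNP0139927.1)
Conditions: TBAF (1.1 equiv), AcOH (1.5 equiv), THF, 0 °C
Reagents that add atoms: none
Why: fluoride-induced cleavage of the aryl silyl ether, with acetic acid keeping the medium from turning basic, should free O7 without removing the epimerisable C3–H next to the ketone.

**Compound list**

1 | 2,2-dimethylchroman | CC1(C)CCc2ccccc2O1 | starting material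
2 | bromoacetyl bromide | BrCC(Br)=O | starting material
3 | 2-bromo-1-(2,2-dimethylchroman-6-yl)ethan-1-one | CC1(C)CCc2cc(C(=O)CBr)ccc2O1 | intermediate
4 | resorcinol | Oc1cccc(O)c1 | starting material
5 | chloromethyl methyl ether | COCCl | starting material
6 | 1,3-bis(methoxymethoxy)benzene | COCOc1cccc(OCOC)c1 | intermediate
7 | prenyl bromide (1-bromo-3-methylbut-2-ene) | CC(C)=CCBr | starting material
8 | 2-lithio-1,3-bis(methoxymethoxy)benzene | [Li]c1c(OCOC)cccc1OCOC | intermediate
9 | 1,3-bis(methoxymethoxy)-2-(3-methylbut-2-en-1-yl)benzene | COCOc1cccc(OCOC)c1CC=C(C)C | intermediate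
10 | allyl chloroformate | C=CCOC(Cl)=O | starting material
11 | 4-lithio-1,3-bis(methoxymethoxy)-2-(3-methylbut-2-en-1-yl)benzene | [Li]c1ccc(OCOC)c(CC=C(C)C)c1OCOC | intermediate
12 | allyl 2,4-bis(methoxymethoxy)-3-(3-methylbut-2-en-1-yl)benzoate | C=CCOC(=O)c1ccc(OCOC)c(CC=C(C)C)c1OCOC | intermediate
13 | allyl 2,4-dihydroxy-3-(3-methylbut-2-en-1-yl)benzoate | C=CCOC(=O)c1ccc(O)c(CC=C(C)C)c1O | intermediate
14 | chlorotriisopropylsilane | CC(C)[Si](Cl)(C(C)C)C(C)C | starting material
15 | allyl 2-hydroxy-3-(3-methylbut-2-en-1-yl)-4-(triisopropylsilyloxy)benzoate | C=CCOC(=O)c1ccc(O[Si](C(C)C)(C(C)C)C(C)C)c(CC=C(C)C)c1O | intermediate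
16 | allyl 2-[2-(2,2-dimethylchroman-6-yl)-2-oxoethoxy]-3-(3-methylbut-2-en-1-yl)-4-(triisopropylsilyloxy)benzoate | C=CCOC(=O)c1ccc(O[Si](C(C)C)(C(C)C)C(C)C)c(CC=C(C)C)c1OCC(=O)c1ccc2c(c1)CCC(C)(C)O2 | intermediate
17 | rac-allyl 2-[2-(2,2-dimethylchroman-6-yl)-2-hydroxyethoxy]-3-(3-methylbut-2-en-1-yl)-4-(triisopropylsilyloxy)benzoate | C=CCOC(=O)c1ccc(O[Si](C(C)C)(C(C)C)C(C)C)c(CC=C(C)C)c1OCC(O)c1ccc2c(c1)CCC(C)(C)O2 | intermediate
18 | rac-2-[2-(2,2-dimethylchroman-6-yl)-2-hydroxyethoxy]-3-(3-methylbut-2-en-1-yl)-4-(triisopropylsilyloxy)benzoic acid | OC(=O)c1ccc(O[Si](C(C)C)(C(C)C)C(C)C)c(CC=C(C)C)c1OCC(O)c1ccc2c(c1)CCC(C)(C)O2 | intermediate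
19 | 1-chloro-N,N,2-trimethylprop-1-en-1-amine | CC(C)=C(Cl)N(C)C | starting material
20 | rac-2-[2-chloro-2-(2,2-dimethylchroman-6-yl)ethoxy]-3-(3-methylbut-2-en-1-yl)-4-(triisopropylsilyloxy)benzoyl chloride | CC(C)=CCc1c(O[Si](C(C)C)(C(C)C)C(C)C)ccc(C(Cl)=O)c1OCC(Cl)c1ccc2c(c1)CCC(C)(C)O2 | intermediate
21 | (3R)-3-(2,2-dimethylchroman-6-yl)-8-(3-methylbut-2-en-1-yl)-7-(triisopropylsilyloxy)chroman-4-one | CC(C)=CCc1c(O[Si](C(C)C)(C(C)C)C(C)C)ccc2c1OC[C@@H](c1ccc3c(c1)CCC(C)(C)O3)C2=O | intermediate
22 | (3R)-3-(2,2-dimethylchroman-6-yl)-7-hydroxy-8-(3-methylbut-2-en-1-yl)chroman-4-one | CC(C)=CCc1c(O)ccc2c1OC[C@@H](c1ccc3c(c1)CCC(C)(C)O3)C2=O | target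

**Step count and risks**

Total steps: 12. Longest linear sequence: 11 (steps 2–12, from resorcinol).

Steps most likely to fail:

1. Step 11 (the proposed new method). The ring A aryloxide may be lost by beta-elimination from the benzylic nickel or radical intermediate. Coupling between molecules, benzylic homocoupling or decarbonylation of the acylnickel may outrun ring closure. Enantioinduction in the cyclic transition state may be weak.
Fallback, known chemistry, setting out from 9 (with 1 as second component) and coming back at 21: aryllithium 11, made from 9 as in step 4, would be acylated with N-methoxy-N-methylacetamide to the methyl ketone 1-[2,4-bis(methoxymethoxy)-3-(3-methylbut-2-en-1-yl)phenyl]ethan-1-one F1. Compound 1 would be brominated para to oxygen (N-bromosuccinimide, MeCN, 0 °C) to 6-bromo-2,2-dimethylchroman F2. Palladium-catalysed ketone alpha-arylation of F1 with F2 (Pd(OAc)2, XPhos, NaOt-Bu, toluene, 70 °C) should give the deoxybenzoin 1-[2,4-bis(methoxymethoxy)-3-(3-methylbut-2-en-1-yl)phenyl]-2-(2,2-dimethylchroman-6-yl)ethan-1-one F3. Aqueous HCl would free 1-[2,4-dihydroxy-3-(3-methylbut-2-en-1-yl)phenyl]-2-(2,2-dimethylchroman-6-yl)ethan-1-one F4, and TIPSCl/imidazole would silylate the 4-OH to 2-(2,2-dimethylchroman-6-yl)-1-[2-hydroxy-3-(3-methylbut-2-en-1-yl)-4-(triisopropylsilyloxy)phenyl]ethan-1-one F5. N,N-Dimethylformamide dimethyl acetal (toluene, 90 °C) supplies C2 and closes ring C to the isoflavone 3-(2,2-dimethylchroman-6-yl)-8-(3-methylbut-2-en-1-yl)-7-(triisopropylsilyloxy)-4H-chromen-4-one F6. Asymmetric transfer hydrogenation (RuCl(p-cymene)[(R,R)-TsDPEN], HCO2H/Et3N) should reduce the C2=C3 bond and then the ketone with dynamic kinetic resolution through the epimerising isoflavanone, giving the cis alcohol (3R,4R)-3-(2,2-dimethylchroman-6-yl)-8-(3-methylbut-2-en-1-yl)-7-(triisopropylsilyloxy)chroman-4-ol F7. Dess–Martin oxidation buffered with NaHCO3 would return the ketone without touching C3, giving 21.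

2. Step 10. The hydroxy acid chloride may close to a seven-membered lactone before the alcohol is chlorinated. The benzylic chloride may lose HCl to the aryl styryl ether, or hydrolyse on handling.
Fallback, setting out from 18 and coming back at 20, separates the two chlorinations with the acid masked: TBSCl (1.0 equiv) and imidazole in DMF at 0 °C should silylate the carboxyl group first, giving tert-butyldimethylsilyl rac-2-[2-(2,2-dimethylchroman-6-yl)-2-hydroxyethoxy]-3-(3-methylbut-2-en-1-yl)-4-(triisopropylsilyloxy)benzoate F8. MsCl/Et3N in CH2Cl2 would convert the electron-rich benzylic alcohol by way of its mesylate to tert-butyldimethylsilyl rac-2-[2-chloro-2-(2,2-dimethylchroman-6-yl)ethoxy]-3-(3-methylbut-2-en-1-yl)-4-(triisopropylsilyloxy)benzoate F9. Oxalyl chloride with catalytic DMF then turns the silyl ester into the acid chloride under neutral conditions, giving 20.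

3. Step 4. The base may deprotonate the benzylic–allylic CH2 of the prenyl group in place of the ring, and the aryllithium may add a second time to the new ester.
Fallback, setting out from 9 and coming back at 13, replaces lithiation by electrophilic carboxylation: mild aqueous HCl in MeOH would remove both acetals to give 2-(3-methylbut-2-en-1-yl)benzene-1,3-diol F10. Kolbe–Schmitt carboxylation (KHCO3, CO2, glycerol, 120 °C, then acidification) should enter ortho to one hydroxyl and para to the other, giving 2,4-dihydroxy-3-(3-methylbut-2-en-1-yl)benzoic acid F11. Alkylation of the carboxylate alone (allyl bromide, KHCO3, DMF, rt) gives 13, which also makes step 5 unnecessary.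

**Further compounds**

F1 | step 11 | 1-[2,4-bis(methoxymethoxy)-3-(3-methylbut-2-en-1-yl)phenyl]ethan-1-one | CC(=O)c1ccc(OCOC)c(CC=C(C)C)c1OCOC
F2 | step 11 | 6-bromo-2,2-dimethylchroman | CC1(C)CCc2cc(Br)ccc2O1
F3 | step 11 | 1-[2,4-bis(methoxymethoxy)-3-(3-methylbut-2-en-1-yl)phenyl]-2-(2,2-dimethylchroman-6-yl)ethan-1-one | COCOc1ccc(C(=O)Cc2ccc3c(c2)CCC(C)(C)O3)c(OCOC)c1CC=C(C)C
F4 | step 11 | 1-[2,4-dihydroxy-3-(3-methylbut-2-en-1-yl)phenyl]-2-(2,2-dimethylchroman-6-yl)ethan-1-one | CC(C)=CCc1c(O)ccc(C(=O)Cc2ccc3c(c2)CCC(C)(C)O3)c1O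
F5 | step 11 | 2-(2,2-dimethylchroman-6-yl)-1-[2-hydroxy-3-(3-methylbut-2-en-1-yl)-4-(triisopropylsilyloxy)phenyl]ethan-1-one | CC(C)=CCc1c(O[Si](C(C)C)(C(C)C)C(C)C)ccc(C(=O)Cc2ccc3c(c2)CCC(C)(C)O3)c1O
F6 | step 11 | 3-(2,2-dimethylchroman-6-yl)-8-(3-methylbut-2-en-1-yl)-7-(triisopropylsilyloxy)-4H-chromen-4-one | CC(C)=CCc1c(O[Si](C(C)C)(C(C)C)C(C)C)ccc2c1OC=C(c1ccc3c(c1)CCC(C)(C)O3)C2=O
F7 | step 11 | (3R,4R)-3-(2,2-dimethylchroman-6-yl)-8-(3-methylbut-2-en-1-yl)-7-(triisopropylsilyloxy)chroman-4-ol | CC(C)=CCc1c(O[Si](C(C)C)(C(C)C)C(C)C)ccc2c1OC[C@@H](c1ccc3c(c1)CCC(C)(C)O3)[C@H]2O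
F8 | step 10 | tert-butyldimethylsilyl rac-2-[2-(2,2-dimethylchroman-6-yl)-2-hydroxyethoxy]-3-(3-methylbut-2-en-1-yl)-4-(triisopropylsilyloxy)benzoate | CC(C)=CCc1c(O[Si](C(C)C)(C(C)C)C(C)C)ccc(C(=O)O[Si](C)(C)C(C)(C)C)c1OCC(O)c1ccc2c(c1)CCC(C)(C)O2
F9 | step 10 | tert-butyldimethylsilyl rac-2-[2-chloro-2-(2,2-dimethylchroman-6-yl)ethoxy]-3-(3-methylbut-2-en-1-yl)-4-(triisopropylsilyloxy)benzoate | CC(C)=CCc1c(O[Si](C(C)C)(C(C)C)C(C)C)ccc(C(=O)O[Si](C)(C)C(C)(C)C)c1OCC(Cl)c1ccc2c(c1)CCC(C)(C)O2
F10 | step 4 | 2-(3-methylbut-2-en-1-yl)benzene-1,3-diol | CC(C)=CCc1c(O)cccc1O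
F11 | step 4 | 2,4-dihydroxy-3-(3-methylbut-2-en-1-yl)benzoic acid | CC(C)=CCc1c(O)ccc(C(=O)O)c1O
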